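Both halves of the target are the same 7-acetyl-3,6,8-trihydroxy-4,4-dimethylnaphthalen-1(4H)-one, joined by a CH2 group between their C2 atoms, so the plan is one monomer plus a closing formaldehyde condensation. The monomer is disconnected at C4–C4a: the gem-dimethyl quaternary carbon C4 of ring B is traced back to the internal carbon of an isopropenyl group, which is arylated by C4a of ring A while its CH2 terminus is reduced to methyl. A single palladium-catalysed reductive cyclisation thus closes ring B and creates the hydrogen-free benzylic quaternary centre. Its substrate is an aryl bromide bearing, ortho to bromine, an E-configured β-methoxy dienone chain that ends in the isopropenyl group.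

Key step: step 6

Remark: each half is numbered as a naphthalen-1(4H)-one (ring A = C4a, C5–C8, C8a; ring B = C1–C4, C4a, C8a), and the target is taken as the drawn 3-hydroxy-1-oxo enol tautomer, which equilibrates freely with its other enol forms.

Step 1
Reactants: 1 1-bromo-3,5-dimethoxybenzene
Product: 4 1-(4-bromo-2,6-dimethoxyphenyl)ethan-1-one, via aryllithium 2 (not isolated), via tetrahedral lithium alkoxide 3 (not isolated)
Conditions: LiN(i-Pr)2 (1.1 equiv), THF, −78 °C; then MeC(O)N(OMe)Me, −78 → 0 °C; 1 M HCl
Reagents that add atoms: N-methoxy-N-methylacetamide, CC(=O)N(C)OC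
Why: Directed ortho-metalation followed by Weinreb ketone synthesis: the amide base leaves the C–Br bond alone and should remove the proton flanked by both methoxy groups (para to bromine, so no aryne can form), and adduct 3 collapses to the ketone only on acidic quench, which prevents double addition.

Step 2
Reactants: 4 1-(4-bromo-2,6-dimethoxyphenyl)ethan-1-one
Product: 6 3-acetyl-6-bromo-2,4-dimethoxybenzaldehyde, via α-chloro ether 5 (not isolated)
Conditions: Cl2CHOMe, TiCl4, CH2Cl2, 0 °C → rt; then ice-cold 1 M HCl
Reagents that add atoms: dichloromethyl methyl ether, COC(Cl)Cl; water, O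
Why: Rieche formylation (electrophilic aromatic substitution): the two free ring positions are equivalent, each ortho to one methoxy group and para to the other, the acetyl group is twisted out of conjugation by its two ortho substituents, and the first formyl group should shut down a second substitution.

Step 3
Reactants: 6 3-acetyl-6-bromo-2,4-dimethoxybenzaldehyde; 7 2-methylbut-1-en-3-yne
Product: 9 racemic 1-(3-acetyl-6-bromo-2,4-dimethoxyphenyl)-4-methylpent-4-en-2-yn-1-ol, via lithium enynide 8 (not isolated)
Conditions: 7, n-BuLi, THF, −78 °C; then 6, −78 °C; sat. aq. NH4Cl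
Reagents that add atoms: none
Why: 1,2-Addition of a lithium acetylide to an aldehyde: at −78 °C the formyl group should react much faster than the methyl ketone, whose carbonyl is shielded by two ortho substituents, and the new carbinol centre is formed as a racemate that step 4 removes.

Step 4
Reactants: 9 racemic 1-(3-acetyl-6-bromo-2,4-dimethoxyphenyl)-4-methylpent-4-en-2-yn-1-ol
Product: 10 1-(3-acetyl-6-bromo-2,4-dimethoxyphenyl)-4-methylpent-4-en-2-yn-1-one
Conditions: Dess–Martin periodinane, CH2Cl2, 0 °C → rt
Reagents that add atoms: none
Why: Dess–Martin oxidation of a secondary benzylic propargylic alcohol under near-neutral conditions, which should leave the enyne, the aryl bromide and the methyl ketone untouched and destroys the racemic carbinol centre.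

Step 5
Reactants: 10 1-(3-acetyl-6-bromo-2,4-dimethoxyphenyl)-4-methylpent-4-en-2-yn-1-one
Product: 11 (E)-1-(3-acetyl-6-bromo-2,4-dimethoxyphenyl)-3-methoxy-4-methylpenta-2,4-dien-1-one
Conditions: MeOH, PMe3 (10 mol %), CH2Cl2, 0 °C → rt
Reagents that add atoms: methanol, CO
Why: Phosphine-catalysed oxa-Michael addition of methanol to the alkyne carbon β to the ketone: the γ-carbon carries no hydrogen, so phosphine-induced isomerisation is excluded, and reversible addition of the catalyst should funnel the enol ether to its thermodynamically preferred E isomer, in which methoxy is trans to the carbonyl group and the aroyl and isopropenyl groups are cis.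

Step 6
Reactants: 11 (E)-1-(3-acetyl-6-bromo-2,4-dimethoxyphenyl)-3-methoxy-4-methylpenta-2,4-dien-1-one
Product: 14 7-acetyl-3,6,8-trimethoxy-4,4-dimethylnaphthalen-1(4H)-one, via arylpalladium bromide 12 (not isolated), via neopentylpalladium bromide 13 (not isolated)
Conditions: Pd(OAc)2 (10 mol %), PPh3 (25 mol %), HCO2Na (1.5 equiv), Et4NCl (1 equiv), DMF, 80 °C
Reagents that add atoms: none
Why: Reductive Heck cyclisation: zerovalent palladium, formed from Pd(OAc)2 and PPh3, inserts into the C4a–Br bond to give 12, syn carbopalladation places C4a on the internal carbon of the isopropenyl group (the future C4) and gives the divalent alkylpalladium 13, and exchange of bromide for formate, loss of CO2 and C–H reductive elimination turn its CH2–Pd group into the second methyl group. The closest known reaction type is the intramolecular Mizoroki–Heck insertion of aryl halides into 1,1-disubstituted alkenes with formate as terminal hydride donor, an established way to build benzylic quaternary carbons. Ring B is closed in the 6-exo-trig mode. The product has no stereocentre, since C4 ends up with two identical methyl groups and the transient centre in 13 disappears on reduction. Three selectivities are needed: 6-exo insertion ahead of 7-endo insertion, ring closure ahead of hydride transfer to 12, and reduction of 13 ahead of any rearrangement. They should be secured by the E enol ether, which holds the isopropenyl group cis to the aroyl group within reach of palladium, by the low solubility of HCO2Na in DMF, which keeps hydride delivery slower than the intramolecular insertion, and by the lack of hydrogen on C4, which leaves 13 no β-hydride pathway.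

Step 7
Reactants: 14 7-acetyl-3,6,8-trimethoxy-4,4-dimethylnaphthalen-1(4H)-one
Product: 15 7-acetyl-3,6,8-trihydroxy-4,4-dimethylnaphthalen-1(4H)-one
Conditions: BBr3 (6 equiv), CH2Cl2, −78 °C → rt; then H2O, 0 °C → rt
Reagents that add atoms: none
Why: Ether cleavage by BBr3: boron binds the ether and carbonyl oxygens and bromide removes each methyl group by SN2 attack, the two aryl ethers being activated by chelation to the neighbouring acetyl and C1 carbonyl groups and the C3 vinylogous ester reacting like an ester, so that one operation should free all three hydroxyl groups.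

Step 8
Reactants: 15 7-acetyl-3,6,8-trihydroxy-4,4-dimethylnaphthalen-1(4H)-one (two molecules); 16 formaldehyde
Product: 19 2,2'-methylenebis[7-acetyl-3,6,8-trihydroxy-4,4-dimethylnaphthalen-1(4H)-one] (CNP0295164.0), via hydroxymethyl adduct 17 (not isolated), via methylidene trione 18 (not isolated)
Conditions: 37 % aq. CH2O (0.5 equiv), NaOAc (cat.), EtOH–H2O, rt
Reagents that add atoms: none
Why: Knoevenagel condensation followed by Michael addition, the standard route from cyclic 1,3-diones and formaldehyde to methylene-bridged dimers: C2 of the vinylogous acid 15 is by far the most nucleophilic carbon, enedione 18 should be captured at once by a second molecule of 15, and the limiting amount of formaldehyde should leave the hindered aromatic C5 untouched.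

Compound list
1 | 1-bromo-3,5-dimethoxybenzene | COc1cc(Br)cc(OC)c1 | starting material
2 | (4-bromo-2,6-dimethoxyphenyl)lithium | [Li]c1c(OC)cc(Br)cc1OC | intermediate
3 | lithium 1-(4-bromo-2,6-dimethoxyphenyl)-1-[methoxy(methyl)amino]ethan-1-olate | CC(O[Li])(N(C)OC)c1c(OC)cc(Br)cc1OC | intermediate
4 | 1-(4-bromo-2,6-dimethoxyphenyl)ethan-1-one | CC(=O)c1c(OC)cc(Br)cc1OC | intermediate
5 | racemic 1-{4-bromo-3-[chloro(methoxy)methyl]-2,6-dimethoxyphenyl}ethan-1-one | CC(=O)c1c(OC)cc(Br)c(C(Cl)OC)c1OC | intermediate
6 | 3-acetyl-6-bromo-2,4-dimethoxybenzaldehyde | CC(=O)c1c(OC)cc(Br)c(C=O)c1OC | intermediate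
7 | 2-methylbut-1-en-3-yne | C=C(C)C#C | starting material
8 | lithium 3-methylbut-3-en-1-yn-1-ide | [Li]C#CC(C)=C | intermediate
9 | racemic 1-(3-acetyl-6-bromo-2,4-dimethoxyphenyl)-4-methylpent-4-en-2-yn-1-ol | CC(=O)c1c(OC)cc(Br)c(C(O)C#CC(C)=C)c1OC | intermediate
10 | 1-(3-acetyl-6-bromo-2,4-dimethoxyphenyl)-4-methylpent-4-en-2-yn-1-one | CC(=O)c1c(OC)cc(Br)c(C(=O)C#CC(C)=C)c1OC | intermediate
11 | (E)-1-(3-acetyl-6-bromo-2,4-dimethoxyphenyl)-3-methoxy-4-methylpenta-2,4-dien-1-one | CC(=O)c1c(OC)cc(Br)c(C(=O)/C=C(/OC)C(C)=C)c1OC | intermediate
12 | bromo{4-acetyl-3,5-dimethoxy-2-[(E)-3-methoxy-4-methylpenta-2,4-dienoyl]phenyl}palladium (divalent palladium, phosphine ligands not drawn) | CC(=O)c1c(OC)cc([Pd]Br)c(C(=O)/C=C(/OC)C(C)=C)c1OC | intermediate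
13 | bromo[(7-acetyl-3,6,8-trimethoxy-4-methyl-1-oxo-1,4-dihydronaphthalen-4-yl)methyl]palladium (divalent palladium, racemic at C4, phosphine ligands not drawn) | CC(=O)c1c(OC)cc2c(c1OC)C(=O)C=C(OC)C2(C)C[Pd]Br | intermediate
14 | 7-acetyl-3,6,8-trimethoxy-4,4-dimethylnaphthalen-1(4H)-one | CC(=O)c1c(OC)cc2c(c1OC)C(=O)C=C(OC)C2(C)C | intermediate
15 | 7-acetyl-3,6,8-trihydroxy-4,4-dimethylnaphthalen-1(4H)-one | CC(=O)c1c(O)cc2c(c1O)C(=O)C=C(O)C2(C)C | intermediate
16 | formaldehyde | C=O | starting material
17 | 7-acetyl-3,6,8-trihydroxy-2-(hydroxymethyl)-4,4-dimethylnaphthalen-1(4H)-one | CC(=O)c1c(O)cc2c(c1O)C(=O)C(CO)=C(O)C2(C)C | intermediate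
18 | 7-acetyl-6,8-dihydroxy-4,4-dimethyl-2-methylidenenaphthalene-1,3(2H,4H)-dione | CC(=O)c1c(O)cc2c(c1O)C(=O)C(=C)C(=O)C2(C)C | intermediate
19 | 2,2'-methylenebis[7-acetyl-3,6,8-trihydroxy-4,4-dimethylnaphthalen-1(4H)-one] (CNP0295164.0) | CC(=O)c1c(O)cc2c(c1O)C(=O)C(CC1=C(O)C(C)(C)c3cc(O)c(C(C)=O)c(O)c3C1=O)=C(O)C2(C)C | target

Total step count: 8
Longest linear sequence: 8 steps (1 → 19)

Steps most likely to fail

1. Step 6. Bromine may be lost by hydride transfer to the arylpalladium species before the ring closes. The alkene may also insert at its terminus (7-endo), or the alkylpalladium species may be captured by the neighbouring enol ether double bond before it is reduced. The fallback sets out from 11. Hydrogenation of the isopropenyl group with RhCl(PPh3)3 and H2 (1 atm, toluene–EtOH, rt) spares the aryl bromide and the trisubstituted enol ether and should give (E)-1-(3-acetyl-6-bromo-2,4-dimethoxyphenyl)-3-methoxy-4-methylpent-2-en-1-one F1. Treatment of F1 with Pd(OAc)2, P(t-Bu)3·HBF4 and Cs2CO3 in dilute toluene at 100 °C should generate the γ-dienolate of the vinylogous ester and close the same C4–C4a bond by intramolecular palladium-catalysed enolate arylation. The acetyl enolate cannot reach C4a, and dilution disfavours its intermolecular arylation. The route is rejoined at 14.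

2. Step 2. Electrophilic substitution may be sluggish on a ring that carries an acyl group and a bromine, and chelation of TiCl4 may strip an ortho methyl ether. The fallback sets out from 4. Ring iodination with N-iodosuccinimide and CF3CO2H in MeCN at the same, uniquely activated position should give 1-(4-bromo-3-iodo-2,6-dimethoxyphenyl)ethan-1-one F2. Palladium-catalysed formylation of the carbon–iodine bond of F2 (PdCl2(PPh3)2, CO 1 atm, HCO2Na, DMF, 80 °C) should outpace insertion into the carbon–bromine bond and rejoins the route at 6.

3. Step 3. The acetylide may enolise or attack the methyl ketone instead of adding cleanly to the aldehyde, which would lead to aldol-type coupling and incomplete conversion. The fallback sets out from 6. Pinnick oxidation (NaClO2, NaH2PO4, 2-methylbut-2-ene, t-BuOH–H2O) should give 3-acetyl-6-bromo-2,4-dimethoxybenzoic acid F3. Oxalyl chloride with catalytic DMF in CH2Cl2 should convert F3 into 3-acetyl-6-bromo-2,4-dimethoxybenzoyl chloride F4. Acyl Sonogashira coupling of F4 with 7 (PdCl2(PPh3)2, CuI, Et3N, THF, rt) should then give the ynone directly. The route is rejoined at 10, and step 4 is no longer needed.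

Further compounds
F1 | step 6 | (E)-1-(3-acetyl-6-bromo-2,4-dimethoxyphenyl)-3-methoxy-4-methylpent-2-en-1-one | CC(=O)c1c(OC)cc(Br)c(C(=O)/C=C(/OC)C(C)C)c1OC
F2 | step 2 | 1-(4-bromo-3-iodo-2,6-dimethoxyphenyl)ethan-1-one | CC(=O)c1c(OC)cc(Br)c(I)c1OC
F3 | step 3 | 3-acetyl-6-bromo-2,4-dimethoxybenzoic acid | CC(=O)c1c(OC)cc(Br)c(C(=O)O)c1OC
F4 | step 3 | 3-acetyl-6-bromo-2,4-dimethoxybenzoyl chloride | CC(=O)c1c(OC)cc(Br)c(C(=O)Cl)c1OC
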